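The pyran ring is opened at O1–C2 by a retro-oxa-6π step to a vinylogous ortho-quinone methide, and C4–C3 is cut back to a salicylaldehyde (chromene numbering). In one operation an amine-catalysed Petasis reaction of aldehyde 5 with isobutenylboronic acid 6 forms C4–C3, expels the amine and closes the pyran by electrocyclisation, rearomatising ring A. It exploits the ortho relation of O1 on C8a to C4 on C4a, the para C7 alkoxy donor and the C5 phenethyl group, which turns the diene towards O1. The precursor is a 4-prenyloxy-6-phenethylsalicylaldehyde whose formyl group also fixes regiochemistry and acidifies the C7 hydroxyl, so no protecting group is needed.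

Key step: step 3

Remark: dihydroresveratrol 1 is taken as a purchasable compound (it is also the hydrogenation product of resveratrol); the target has no stereocentre and its ring alkene is cis by ring constraint; ring A is the benzo ring of the chromene and ring B the 4-hydroxyphenyl ring.

Step 1
Reactants: 1 dihydroresveratrol
Product: 3 2,4-dihydroxy-6-[2-(4-hydroxyphenyl)ethyl]benzaldehyde, via aryliminium chloride 2 (not isolated)
Conditions: POCl3 (1.5 equiv), DMF, 0 °C to rt; then ice-water, rt
Reagents that add atoms: N,N-dimethylformamide CN(C)C=O (formyl carbon); water O (formyl oxygen)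
Why: Vilsmeier–Haack formylation: the chloroiminium ion should attack only the doubly activated resorcinol ring A at the carbon para to one hydroxyl and ortho to the other (two sites, equivalent by symmetry), the site that 5-alkylresorcinols such as orcinol and olivetol use, while the less electron-rich ring B is left alone and iminium salt 2 and any transient aryl formate are hydrolysed in the quench.

Step 2
Reactants: 3 2,4-dihydroxy-6-[2-(4-hydroxyphenyl)ethyl]benzaldehyde; 4 prenyl bromide (1-bromo-3-methylbut-2-ene)
Product: 5 2-hydroxy-6-[2-(4-hydroxyphenyl)ethyl]-4-(3-methylbut-2-enyloxy)benzaldehyde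
Conditions: 4 (1.05 equiv), CsHCO3 (1.5 equiv), MeCN, 60 °C
Reagents that add atoms: none
Why: Williamson ether synthesis under acidity control: the weak base CsHCO3 should ionise only the 4-OH, a vinylogous carboxylic acid para to the formyl group and clearly more acidic than the phenol of ring B, the 2-OH is held in a hydrogen bond to the aldehyde, and the allylic bromide 4 is taken up at oxygen by SN2 in the polar aprotic solvent, the same selection that allows 7-O-alkylation of 5,7,4'-trihydroxyflavanones.

Step 3
Reactants: 5 2-hydroxy-6-[2-(4-hydroxyphenyl)ethyl]-4-(3-methylbut-2-enyloxy)benzaldehyde; 6 (2-methylprop-1-en-1-yl)boronic acid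
Product: 9 4-{2-[2,2-dimethyl-7-(3-methylbut-2-enyloxy)-2H-chromen-5-yl]ethyl}phenol (target), via Petasis allylic amine 7 (not isolated), via ortho-quinone methide 8 (not isolated)
Conditions: 6 (1.5 equiv), Bn2NH (0.4 equiv), 1,4-dioxane, 90 °C
Reagents that add atoms: none
Why: Dibenzylamine condenses with the formyl group of 5 to an iminium phenoxide, boronic acid 6 binds the ortho phenoxide O1 as a boronate and hands its alkenyl group to the iminium carbon from within this complex, which forms C4–C3 and gives the allylic amine 7 (Petasis borono-Mannich reaction). At 90 °C the amine is expelled again, pushed by O1 and by the para C7 alkoxy group, so that it turns over as a catalyst and the vinylogous ortho-quinone methide 8 is released. Compound 8 closes the six-membered pyran ring by a thermal disrotatory oxa-6π electrocyclisation over O1=C8a–C4a=C4–C3=C2, which forms O1–C2 and restores the aromaticity of ring A, so the closure is in practice irreversible. The closest known reaction type is the amine-catalysed Petasis synthesis of 2H-chromenes from salicylaldehydes and alkenylboronic acids. The stereocentre at C4 of 7 is racemic and is erased in 8, C2 carries two identical methyl groups and C3=C4 is cis by ring constraint, so no stereocontrol is needed. The step needs the Z geometry at C4a=C4 and chemoselectivity over the free phenol of ring B and the prenyl ether: allylic strain with the C5 phenethyl group turns the dienyl arm towards O1, only the ortho hydroxyl can deliver boron to the iminium ion, addition of amine or phenol to 8 is reversible while the electrocyclisation is not, and 90 °C lies well below the temperature of an aryl prenyl ether Claisen rearrangement.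

Compound list
1 | dihydroresveratrol, 5-[2-(4-hydroxyphenyl)ethyl]benzene-1,3-diol | Oc1ccc(CCc2cc(O)cc(O)c2)cc1 | starting material
2 | {2,4-dihydroxy-6-[2-(4-hydroxyphenyl)ethyl]benzylidene}dimethyliminium chloride | C[N+](C)=Cc1c(O)cc(O)cc1CCc1ccc(O)cc1.[Cl-] | intermediate
3 | 2,4-dihydroxy-6-[2-(4-hydroxyphenyl)ethyl]benzaldehyde | O=Cc1c(O)cc(O)cc1CCc1ccc(O)cc1 | intermediate
4 | prenyl bromide, 1-bromo-3-methylbut-2-ene | CC(C)=CCBr | starting material
5 | 2-hydroxy-6-[2-(4-hydroxyphenyl)ethyl]-4-(3-methylbut-2-enyloxy)benzaldehyde | CC(C)=CCOc1cc(O)c(C=O)c(CCc2ccc(O)cc2)c1 | intermediate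
6 | (2-methylprop-1-en-1-yl)boronic acid | CC(C)=CB(O)O | starting material
7 | racemic 2-[1-(dibenzylamino)-3-methylbut-2-enyl]-3-[2-(4-hydroxyphenyl)ethyl]-5-(3-methylbut-2-enyloxy)phenol | CC(C)=CCOc1cc(O)c(C(C=C(C)C)N(Cc2ccccc2)Cc2ccccc2)c(CCc2ccc(O)cc2)c1 | intermediate
8 | (6Z)-5-[2-(4-hydroxyphenyl)ethyl]-6-(3-methylbut-2-enylidene)-3-(3-methylbut-2-enyloxy)cyclohexa-2,4-dien-1-one | O=C1C=C(OCC=C(C)C)C=C(CCc2ccc(O)cc2)/C1=C/C=C(C)C | intermediate
9 | 4-{2-[2,2-dimethyl-7-(3-methylbut-2-enyloxy)-2H-chromen-5-yl]ethyl}phenol | CC(C)=CCOc1cc(CCc2ccc(O)cc2)c2c(c1)OC(C)(C)C=C2 | target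

Total step count: 3
Longest linear sequence: 3 steps (1 to 3 to 5 to 9)

Steps most likely to fail

Step 3. Iminium formation and alkenyl transfer may be slow at the doubly ortho-substituted, electron-rich aldehyde, so that protodeboronation of 6 runs ahead of C–C bond formation. The fallback sets out from 5 and replaces the boronate transfer by an organometallic 1,2-addition. Excess Me2C=CHMgBr (THF, 0 °C, two equivalents being consumed by the phenols) should give the racemic allylic benzylic alcohol F1. Warming with pyridinium tosylate in toluene should remove water from it. This comes back to the route at the ortho-quinone methide 8, which closes to 9 by the same oxa-6π electrocyclisation.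

Step 2. Discrimination between the three hydroxyl groups may be incomplete, with alkylation also at the oxygen of ring B or at ring carbon. The fallback sets out from 3 and masks ring B.
- TBSCl and imidazole in DMF should give the 4,4'-bis(silyl ether) F2, the chelated 2-OH staying free.
- A catalytic amount of LiOAc in moist DMF at rt should then release only the silyl group on the oxygen para to the formyl group, the far better leaving phenoxide, to give the ring B mono(silyl ether) F3.
- Alkylation with 4 and K2CO3 in acetone should give the prenyl ether silyl ether F4.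
- Bu4NF buffered with AcOH in THF comes back to the route at 5.

Step 1. Attack between the two hydroxyl groups, a second formylation, or lasting O-formylation or O-phosphorylation of the free phenols may erode the regiochemical purity. The fallback sets out from 1 and installs the carbon by halogenation and metalation.
- MOMCl and i-Pr2NEt in CH2Cl2 should give the tris(methoxymethyl) ether F5.
- NBS in MeCN at 0 °C should brominate ring A para to one acetal oxygen and next to the side chain, to give the aryl bromide F6.
- n-BuLi in THF at −78 °C followed by DMF should give the protected aldehyde F7.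
- HCl in MeOH at 40 °C comes back to the route at 3.

Further compounds
F1 | step 3 | racemic 2-(1-hydroxy-3-methylbut-2-enyl)-3-[2-(4-hydroxyphenyl)ethyl]-5-(3-methylbut-2-enyloxy)phenol | CC(C)=CCOc1cc(O)c(C(O)C=C(C)C)c(CCc2ccc(O)cc2)c1
F2 | step 2 | 4-(tert-butyldimethylsilyloxy)-6-{2-[4-(tert-butyldimethylsilyloxy)phenyl]ethyl}-2-hydroxybenzaldehyde | O=Cc1c(O)cc(O[Si](C)(C)C(C)(C)C)cc1CCc1ccc(O[Si](C)(C)C(C)(C)C)cc1
F3 | step 2 | 6-{2-[4-(tert-butyldimethylsilyloxy)phenyl]ethyl}-2,4-dihydroxybenzaldehyde | O=Cc1c(O)cc(O)cc1CCc1ccc(O[Si](C)(C)C(C)(C)C)cc1
F4 | step 2 | 6-{2-[4-(tert-butyldimethylsilyloxy)phenyl]ethyl}-2-hydroxy-4-(3-methylbut-2-enyloxy)benzaldehyde | CC(C)=CCOc1cc(O)c(C=O)c(CCc2ccc(O[Si](C)(C)C(C)(C)C)cc2)c1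
F5 | step 1 | 1,3-bis(methoxymethoxy)-5-{2-[4-(methoxymethoxy)phenyl]ethyl}benzene | COCOc1ccc(CCc2cc(OCOC)cc(OCOC)c2)cc1
F6 | step 1 | 2-bromo-1,5-bis(methoxymethoxy)-3-{2-[4-(methoxymethoxy)phenyl]ethyl}benzene | COCOc1ccc(CCc2cc(OCOC)cc(OCOC)c2Br)cc1
F7 | step 1 | 2,4-bis(methoxymethoxy)-6-{2-[4-(methoxymethoxy)phenyl]ethyl}benzaldehyde | COCOc1ccc(CCc2cc(OCOC)cc(OCOC)c2C=O)cc1
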